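**Structural features**

The target is a 6,7-seco-kaurane. Ring A is a cyclohexane with an equatorial 1-acetoxy group, a gem-dimethyl C4 and a carboxyl carbon C6 on C5. C10 is a spiro carbon shared with the δ-lactone ring B (C10–C20–O–C7(=O)–C8–C9). Ring B is cis-fused through C8–C9 to ring C of a bicyclo[3.2.1]octane, whose two-carbon bridge (ring D) holds the C15 ketone and the C16 methyl group. There are seven stereocentres: C1, C10 and C5 are contiguous on ring A, C10–C9–C8 continue into the lactone, C13 is fixed by the bridge, and C16 carries its methyl on the face turned to C11–C12. Two quaternary carbons, C10 and C8, are separated only by C9, and C8 is the α-carbon of a non-enolisable β-keto lactone. The fragile points are this β-keto lactone (retro-Claisen opening), C16 (epimerisable next to the ketone), C5 (next to the carboxyl), the acetate, and a possible shift of the C7 acyl group from O20 to a free O1. The real difficulty is C10, wedged between oxygenated C1 and crowded C5, with two one-carbon arms (C20 and C9) that differ only in what they become later. The key step exploits exactly this pattern: a quaternary C10 bearing C20H2–O next to the C1 oxygen is what a 1,2-shift in a 2,3-epoxy alcohol leaves behind, so C5–C10 can be made by ring expansion of a cyclopentanol into ring A.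

**Logic of the disconnections**

From 31 back to 29 and 28. No skeletal bond is cut: the C6 carboxyl goes back to the benzyl-protected C6 alcohol, and the C16–H/C17H3 unit to the C16=C17 alkene. The acid and the epimerisable C16 centre are thus made last, and before that C16 is not stereogenic. The forward steps must add hydrogen to the exo face of C16=C17 in 28 and oxidise 29 without disturbing C5, C16 or the acetate.

From 28 to 27. The C16=C17 bond is cut and C17 becomes formaldehyde. This leaves an unsubstituted ring D ketone, so ring D closure need not control C16. The forward step requires that only C16 can enolise, which holds because C8 is quaternary and C12 is already CH2.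

From 27 via 25 to 23. A carbonyl is put back on C12 and then C13–C16 is cut, which opens ring D. The C12 oxygen is the price of a regiodefined C13 nucleophile whose enolate double bond lies outside the new ring. The gain is 23, which has only rings A, B and C and an acetyl group on C8. The forward steps must make C16 electrophilic while the C12 enol silane survives, and later remove the C12 carbonyl without touching the C15 ketone.

From 23 to 21 and 22. C9–C11 and C8–C14 are cut together, which removes ring C and the adjacent stereocentres C8 and C9 in one operation. C8=C9 of 21 is doubly activated, so a cycloaddition is reasonable even at the neopentyl C9. The forward step needs the diene to bond through its nucleophilic end to C9, on the face of C9 that lies on the side of C1.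

From 21 via 20, 18 and 17 to 16, and on to 14 and 15. C8=C9 is cut (aldol-type condensation), then the O20–C7 ester bond; the C1 carbinol goes back to the ketone and the C9 aldehyde to the protected alcohol. Ring B is thereby reduced to an acetoacetate on the C20 hydroxyl of 14. The forward steps must never let the two arms on C10 become equal or exchange the acyl group, and must reduce the C1 ketone from the face of C9.

From 14 to 13. The C5–C10 bond is cut and C5 is rejoined to C1, which contracts ring A to a cyclopentanol and turns C10 into an epoxide carbon. The quaternary centre is thus made by a stereospecific 1,2-shift and not by an enolate alkylation between two crowded carbons. The forward step needs C5 and not C2 to migrate, and needs the (S) epoxide configuration at C10.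

From 13 via 12 to 7 and 10. The epoxide oxygen is removed and C1–C10 is cut. This separates a 2-metallated allyl ether from a cyclopentanone with a single stereocentre. The forward steps need addition trans to the CH2OBn group of 7 and hydroxyl-directed epoxidation of 12 on the correct alkene face.

From 7 via 6 to 1, 4 and 2. C5–C6 is cut next to the carbonyl, and the C2=C3 alkene is restored so that only C5 can be deprotonated. Ring A then comes from one commercial enone and a one-carbon electrophile. The forward step needs absolute control at C5 by the auxiliary 2 and its removal without epimerisation.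

From 10 to 8 and 9. The allylic C–O bond is cut, giving two commercial pieces. The forward step needs substitution at the allylic and not the vinylic bromide.

**Other disconnections considered**

Alternative 1: The cut is C13–C16 together with a temporary C12–C16 bond. In the forward direction a diazomethyl ketone on C8 is decomposed with Rh2(OAc)4 and the carbenoid adds across the C12=C13 alkene of ring C to give the cyclopropyl ketone A1; reductive opening of C12–C16 and introduction of C17 would follow.
- In its favour: a carbenoid has no orbital-alignment handicap when the C15 carbonyl lies inside the new five-membered ring, and the C12=C13 alkene would come from a plain butadiene cycloaddition, so no oxygen has to be placed on C12 and removed again. On the mechanism of the ring D closure itself it is the better of the two plans.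
- Against it: the diazoketone must be made from a quaternary C15 acid derivative beside the lactone; the cyclopropane must open at C12–C16 and not at C13–C16, which would give a bicyclo[2.2.2]octane; A1 still lacks C17; and its tert-butyl ester must be cleaved by acid at the end.
- Comparison: step economy is about equal (diazoketone formation, cyclopropanation, cleavage and C17 introduction against bromination/alkylation, deoxygenation and methylenation). The chosen plan avoids diazomethane chemistry and the cleavage regiochemistry.

Alternative 2: The cut is C8–C15. The silyl ketene acetal of the lactone is coupled by Pd(OAc)2 (divalent palladium) with the terminal carbon of an isopropenyl group on C13, giving A2 with quaternary C8, ring D and an exocyclic C16=C17.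
- In its favour: the nucleophile is the lactone itself with its enol double bond outside the new ring, and C8 and ring D form in one event. The 16-methylene group arrives directly, which is better than the separate methylenation of the chosen plan.
- Against it: ring C with a correctly placed C13 isopropenyl group and the C9 centre must be built beforehand; C15 arrives as CH2 and needs allylic oxidation and a second oxidation; this type of coupling usually consumes a full equivalent of palladium; and the 1-silyl ether must be exchanged for acetate.
- Comparison: the number of redox corrections after ring closure is equal (two oxidations against one deoxygenation and one methylenation). The chosen plan sets C8 and C9 together from the lactone, which Alternative 2 cannot do.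

Alternative 3: The cut is again C13–C16, made by a Claisen rearrangement. The (Z)-ethylidene enol ether of a C15–O–C11 bridged lactone rearranges to the bicyclo[3.2.1]octenone A3, with the C15 ketone and the C16 methyl in place.
- In its favour: the C16 configuration follows from the enol ether geometry, no C12 oxygen is needed, and a sigmatropic shift tolerates crowding. On control of C16 and on redox economy in ring D it is better than the chosen plan.
- Against it: the bridged lactone and its Z-selective ethylidenation are long and uncertain; in A3 ring B is not yet closed (C7 is a protected alcohol, C20 a silyl ether), so oxidation and lactonisation remain; and four protecting groups are carried.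
- Comparison: the chosen plan builds ring B first and uses it as the dienophile, which should save several steps. It pays for this with the C12 carbonyl.

Key step: step 7

Remark: ent-kaurane numbering is kept for all intermediates (C7, C8, C15 and C16 come from the acetoacetyl unit, C11–C14 from the diene, C17 from formaldehyde); the C=N geometry of 3, 5 and 26 is left open; 2, 15 and 22 are taken as commercial.
Remark: the configurations of 13 and 14 were checked against the target (retention at C5, inversion at C10) and are used unchanged; the change made to the key step is the milder chelating Lewis acid ZnBr2, which should spare the PMB ether.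

**Route**

Step 1
Reactants: 1 4,4-dimethylcyclopent-2-en-1-one; 2 (S)-1-amino-2-(methoxymethyl)pyrrolidine (SAMP)
Product: 3 SAMP hydrazone of 1
Conditions: TsOH (cat.), benzene, reflux, Dean–Stark
Reagents that add atoms: none
Why: Hydrazone condensation; the β-carbon of 1 is neopentyl, so conjugate addition of the hydrazine should not compete.

Step 2
Reactants: 3 SAMP hydrazone of 1; 4 benzyl chloromethyl ether
Product: 6 (S)-5-[(benzyloxy)methyl]-4,4-dimethylcyclopent-2-en-1-one, via alkylated SAMP hydrazone 5 (not isolated)
Conditions: LiN(iPr)2, THF, 0 °C; 4, −100 → −78 °C; then sat. aq. (CO2H)2, Et2O, rt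
Reagents that add atoms: water, O
Why: Enders SAMP-hydrazone α-alkylation: only C5 can be deprotonated (C4 is quaternary), and the chelated lithium azaenolate is alkylated on the face predicted by the established model, which corresponds to (S) at the new centre. Two-phase oxalic acid hydrolysis should release the enone without epimerisation.

Step 3
Reactants: 6 (S)-5-[(benzyloxy)methyl]-4,4-dimethylcyclopent-2-en-1-one
Product: 7 (S)-2-[(benzyloxy)methyl]-3,3-dimethylcyclopentan-1-one
Conditions: H2 (1 atm), Pd/C, pyridine (0.5 equiv), EtOAc, rt
Reagents that add atoms: none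
Why: Catalytic hydrogenation of the conjugated alkene; pyridine-poisoned Pd/C spares the benzyl ether and the neutral medium leaves the α-centre alone.

Step 4
Reactants: 8 2,3-dibromoprop-1-ene; 9 4-methoxybenzyl alcohol
Product: 10 2-bromo-3-[(4-methoxybenzyl)oxy]prop-1-ene
Conditions: NaH, THF, 0 °C → rt
Reagents that add atoms: none
Why: Williamson ether synthesis; the alkoxide displaces only the allylic bromide, the vinylic bromide being inert to substitution.

Step 5
Reactants: 10 2-bromo-3-[(4-methoxybenzyl)oxy]prop-1-ene; 7 (S)-2-[(benzyloxy)methyl]-3,3-dimethylcyclopentan-1-one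
Product: 12 (1S,2S)-2-[(benzyloxy)methyl]-1-{3-[(4-methoxybenzyl)oxy]prop-1-en-2-yl}-3,3-dimethylcyclopentan-1-ol, via 2-lithioallyl PMB ether 11 (not isolated)
Conditions: t-BuLi (2.1 equiv), Et2O, −78 °C; CeCl3, THF, −78 °C; then 7, −78 °C
Reagents that add atoms: none
Why: Bromine–lithium exchange and 1,2-addition of the derived organocerium reagent, whose low basicity suppresses enolisation and loss of benzyl oxide. The nucleophile should enter trans to the neighbouring CH2OBn group, leaving OH cis to CH2OBn.

Step 6
Reactants: 12 (1S,2S)-2-[(benzyloxy)methyl]-1-{3-[(4-methoxybenzyl)oxy]prop-1-en-2-yl}-3,3-dimethylcyclopentan-1-ol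
Product: 13 (1S,2S)-2-[(benzyloxy)methyl]-1-[(2S)-2-{[(4-methoxybenzyl)oxy]methyl}oxiran-2-yl]-3,3-dimethylcyclopentan-1-ol
Conditions: VO(acac)2 (5 mol%), t-BuOOH, CH2Cl2, 0 °C → rt
Reagents that add atoms: tert-butyl hydroperoxide, CC(C)(C)OO
Why: Hydroxyl-directed epoxidation through the vanadium alkoxide. In the reactive conformer the small ring CH2 (C2) lies next to the CH2OPMB group and bulky C5 stands perpendicular on the far face (A(1,2) strain model), which should give the (S) epoxide carbon C10.

Step 7
Reactants: 13 (1S,2S)-2-[(benzyloxy)methyl]-1-[(2S)-2-{[(4-methoxybenzyl)oxy]methyl}oxiran-2-yl]-3,3-dimethylcyclopentan-1-ol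
Product: 14 (2S,3R)-3-[(benzyloxy)methyl]-2-(hydroxymethyl)-2-{[(4-methoxybenzyl)oxy]methyl}-4,4-dimethylcyclohexan-1-one
Conditions: ZnBr2 (1.2 equiv), CH2Cl2, 0 °C → rt
Reagents that add atoms: none
Why: ZnBr2 binds the hydroxyl and the epoxide oxygen and weakens the C10–O bond at the tertiary epoxide carbon, while the primary C20–O bond stays intact. In concert the C1–C5 bond, held antiperiplanar to the breaking C10–O bond, shifts to C10 and the C1 oxygen becomes the carbonyl; this is a semipinacol rearrangement of a tertiary 2,3-epoxy alcohol, closest to the known Lewis acid-promoted ring expansions of 1-(oxiranyl)cycloalkanols. Ring A is closed not by cyclisation but by a suprafacial 1,2-shift that enlarges the cyclopentanol by one carbon to the cyclohexanone. The new stereocentre C10 is controlled by the epoxide configuration, because the shift inverts C10; C5 migrates with retention. The step needs C5 and not C2 to migrate; this should follow from the higher migratory aptitude of the more substituted secondary carbon, since both chelated rotamers are accessible. It also needs ionisation at C10 and not C20, which the tertiary centre secures. The trans arrangement of CH2OBn and the oxirane keeps the benzyl ether oxygen from capturing C10, and the mild zinc salt should leave the PMB ether intact. The epoxide oxygen ends as the free C20 hydroxyl, so the two arms on C10 emerge differentiated.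

Step 8
Reactants: 14 (2S,3R)-3-[(benzyloxy)methyl]-2-(hydroxymethyl)-2-{[(4-methoxybenzyl)oxy]methyl}-4,4-dimethylcyclohexan-1-one; 15 2,2,6-trimethyl-4H-1,3-dioxin-4-one
Product: 16 [(1R,6R)-6-[(benzyloxy)methyl]-1-{[(4-methoxybenzyl)oxy]methyl}-5,5-dimethyl-2-oxocyclohexyl]methyl 3-oxobutanoate
Conditions: toluene, 110 °C
Reagents that add atoms: none
Why: Thermal acetoacetylation: retro-[4+2] of the dioxinone gives acetylketene, which is trapped by the only hydroxyl (C20–OH). The neutral medium avoids retro-aldol loss of the hydroxymethyl arm.

Step 9
Reactants: 16 [(1R,6R)-6-[(benzyloxy)methyl]-1-{[(4-methoxybenzyl)oxy]methyl}-5,5-dimethyl-2-oxocyclohexyl]methyl 3-oxobutanoate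
Product: 17 [(1R,6R)-6-[(benzyloxy)methyl]-1-(hydroxymethyl)-5,5-dimethyl-2-oxocyclohexyl]methyl 3-oxobutanoate
Conditions: DDQ, CH2Cl2/pH 7 buffer, 0 °C
Reagents that add atoms: none
Why: Oxidative cleavage of the PMB ether (benzylic hydride abstraction, hydrolysis of the oxocarbenium ion); the plain benzyl ether reacts far more slowly.

Step 10
Reactants: 17 [(1R,6R)-6-[(benzyloxy)methyl]-1-(hydroxymethyl)-5,5-dimethyl-2-oxocyclohexyl]methyl 3-oxobutanoate
Product: 18 [(1R,2S,6R)-6-[(benzyloxy)methyl]-2-hydroxy-1-(hydroxymethyl)-5,5-dimethylcyclohexyl]methyl 3-oxobutanoate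
Conditions: Me4NBH(OAc)3, MeCN/AcOH (1:1), −30 °C
Reagents that add atoms: none
Why: Evans–Saksena hydroxyl-directed reduction: the C9 hydroxyl binds boron and delivers hydride to the C1 carbonyl from the face of C9, so the new hydroxyl is trans to C9 and cis to C20 as in the target. The acetoacetate ketone has no directing hydroxyl and should not be reduced.

Step 11
Reactants: 18 [(1R,2S,6R)-6-[(benzyloxy)methyl]-2-hydroxy-1-(hydroxymethyl)-5,5-dimethylcyclohexyl]methyl 3-oxobutanoate
Product: 20 8-acetyl-C8=C9 spiro lactone (3-acetyl-5,6-dihydro-2H-pyran-2-one spiro-fused at C10 to ring A; 1-OH and 5-CH2OBn cis to C20), via hydroxy aldehyde 19 (not isolated)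
Conditions: TEMPO (cat.), PhI(OAc)2, CH2Cl2, rt; then piperidine (cat.), 0 °C → rt
Reagents that add atoms: none
Why: Chemoselective TEMPO oxidation of the primary C9 alcohol beside the hindered secondary one, then intramolecular Knoevenagel condensation (6-exo-trig aldol, dehydration) closes lactone ring B.

Step 12
Reactants: 20 8-acetyl-C8=C9 spiro lactone with free 1-OH
Product: 21 1-O-acetyl derivative of 20
Conditions: Ac2O, DMAP (cat.), pyridine, CH2Cl2, 0 °C → rt
Reagents that add atoms: acetic anhydride, CC(=O)OC(C)=O
Why: DMAP-catalysed acylation of the only hydroxyl; capping O1 at once prevents transfer of the C7 acyl group from O20 to O1.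

Step 13
Reactants: 21 1-O-acetyl derivative of 20; 22 2-(trimethylsilyloxy)buta-1,3-diene
Product: 23 cis-fused ring C adduct (8-acetyl, C12(OSiMe3)=C13, C11 and C14 cis to C1 on the lactone ring)
Conditions: toluene, 80 °C, sealed tube
Reagents that add atoms: none
Why: Diels–Alder cycloaddition, the concerted equivalent of a double Michael annulation, on the doubly activated C8=C9; the nucleophilic diene terminus bonds to C9, which places the silyl enol ether at C12=C13. Suprafacial addition makes ring C cis-fused with the acetyl trans to C11, and the diene should approach the face of C9 flanked by the acetoxy oxygen on C1 and not the CH2OBn/gem-dimethyl side.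

Step 14
Reactants: 23 cis-fused ring C adduct
Product: 25 12,15-diketone with ring D closed (C13–C16 bond; C16 is CH2), via bromomethyl ketone 24 (not isolated)
Conditions: LiN(SiMe3)2, THF, −78 °C; NBS (inverse addition), −78 °C; then Bu4N[Ph3SiF2], −78 → 0 °C
Reagents that add atoms: none
Why: Kinetic deprotonation at the only acidic ketone position (the C16 methyl; C8 is quaternary) and bromination of the lithium enolate, which should outpace the neutral silyl enol ether. Fluoride then unmasks the C12 enolate regiospecifically, and C13 displaces the primary bromide by intramolecular SN2 (5-exo-tet, enolate double bond outside the new ring), closing ring D and fixing C13 through the 1,3-diaxial bridge.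

Step 15
Reactants: 25 12,15-diketone
Product: 27 15-ketone with C12 as CH2, via C12 tosylhydrazone 26 (not isolated)
Conditions: TsNHNH2 (1.05 equiv), EtOH, rt; then catecholborane, CHCl3, 0 °C; NaOAc·3H2O, 60 °C
Reagents that add atoms: none
Why: Reductive deoxygenation through the tosylhydrazone (Caglioti-type, catecholborane variant); the hydrazone should form at the unhindered C12 cyclohexanone and not at the neopentyl bridged C15 ketone, and hydride addition with loss of sulfinate and N2 gives the methylene group.

Step 16
Reactants: 27 15-ketone with C12 as CH2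
Product: 28 16-methylene-15-ketone
Conditions: (CH2O)n, PhNHMe·CF3CO2H, THF, 65 °C
Reagents that add atoms: paraformaldehyde (as formaldehyde), C=O
Why: α-Methylenation by Mannich condensation and elimination under mildly acidic conditions; C16 is the only enolisable position, and acetate and lactone are not exposed to base.

Step 17
Reactants: 28 16-methylene-15-ketone
Product: 29 (16R)-16-methyl-15-ketone with free C6 alcohol
Conditions: H2 (1 atm), Pd/C, EtOAc/EtOH, rt
Reagents that add atoms: none
Why: Catalytic hydrogenation of the exocyclic enone from the exo face (the side of the one-carbon bridge C14), which places the methyl toward C12 (16R), with hydrogenolysis of the benzyl ether in the same operation.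

Step 18
Reactants: 29 (16R)-16-methyl-15-ketone with free C6 alcohol
Product: 31 target acid, via C6 aldehyde 30 (not isolated)
Conditions: TEMPO (cat.), NaOCl (cat.), NaClO2, MeCN/phosphate buffer pH 6.7, 35 °C
Reagents that add atoms: sodium chlorite, [Na+].[O-]Cl=O
Why: TEMPO-catalysed oxidation to the aldehyde and chlorite oxidation in one pot; the buffered medium should avoid enolisation at C5 and C16 and leave acetate and β-keto lactone intact.

**Compound list**

1 | 4,4-dimethylcyclopent-2-en-1-one | CC1(C)CC(=O)C=C1 | starting material
2 | (S)-1-amino-2-(methoxymethyl)pyrrolidine (SAMP) | COC[C@@H]1CCCN1N | starting material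
3 | SAMP hydrazone of 1 | COC[C@@H]1CCCN1N=C1CC(C)(C)C=C1 | intermediate
4 | benzyl chloromethyl ether | ClCOCc1ccccc1 | starting material
5 | alkylated SAMP hydrazone (hydrazone of 6) | COC[C@@H]1CCCN1N=C1C=CC(C)(C)[C@H]1COCc1ccccc1 | intermediate
6 | (S)-5-[(benzyloxy)methyl]-4,4-dimethylcyclopent-2-en-1-one | O=C1C=CC(C)(C)[C@H]1COCc1ccccc1 | intermediate
7 | (S)-2-[(benzyloxy)methyl]-3,3-dimethylcyclopentan-1-one | O=C1CCC(C)(C)[C@H]1COCc1ccccc1 | intermediate
8 | 2,3-dibromoprop-1-ene | C=C(Br)CBr | starting material
9 | 4-methoxybenzyl alcohol | COc1ccc(CO)cc1 | starting material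
10 | 2-bromo-3-[(4-methoxybenzyl)oxy]prop-1-ene | C=C(Br)COCc1ccc(OC)cc1 | intermediate
11 | 2-lithio-3-[(4-methoxybenzyl)oxy]prop-1-ene | [Li]C(=C)COCc1ccc(OC)cc1 | intermediate
12 | (1S,2S)-2-[(benzyloxy)methyl]-1-{3-[(4-methoxybenzyl)oxy]prop-1-en-2-yl}-3,3-dimethylcyclopentan-1-ol | O[C@]1(CCC(C)(C)[C@H]1COCc2ccccc2)C(=C)COCc3ccc(OC)cc3 | intermediate
13 | (1S,2S)-2-[(benzyloxy)methyl]-1-[(2S)-2-{[(4-methoxybenzyl)oxy]methyl}oxiran-2-yl]-3,3-dimethylcyclopentan-1-ol | O[C@]1(CCC(C)(C)[C@H]1COCc2ccccc2)[C@]3(CO3)COCc4ccc(OC)cc4 | intermediate
14 | (2S,3R)-3-[(benzyloxy)methyl]-2-(hydroxymethyl)-2-{[(4-methoxybenzyl)oxy]methyl}-4,4-dimethylcyclohexan-1-one | O=C1CCC(C)(C)[C@@H](COCc2ccccc2)[C@]1(CO)COCc1ccc(OC)cc1 | intermediate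
15 | 2,2,6-trimethyl-4H-1,3-dioxin-4-one | CC1=CC(=O)OC(C)(C)O1 | starting material
16 | [(1R,6R)-6-[(benzyloxy)methyl]-1-{[(4-methoxybenzyl)oxy]methyl}-5,5-dimethyl-2-oxocyclohexyl]methyl 3-oxobutanoate | O=C1CCC(C)(C)[C@@H](COCc2ccccc2)[C@]1(COC(=O)CC(C)=O)COCc1ccc(OC)cc1 | intermediate
17 | [(1R,6R)-6-[(benzyloxy)methyl]-1-(hydroxymethyl)-5,5-dimethyl-2-oxocyclohexyl]methyl 3-oxobutanoate | O=C1CCC(C)(C)[C@@H](COCc2ccccc2)[C@]1(COC(=O)CC(C)=O)CO | intermediate
18 | [(1R,2S,6R)-6-[(benzyloxy)methyl]-2-hydroxy-1-(hydroxymethyl)-5,5-dimethylcyclohexyl]methyl 3-oxobutanoate | O[C@H]1CCC(C)(C)[C@@H](COCc2ccccc2)[C@]1(COC(=O)CC(C)=O)CO | intermediate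
19 | C9 aldehyde of 18 (1-OH free, acetoacetate on O20) | O[C@H]1CCC(C)(C)[C@@H](COCc2ccccc2)[C@]1(COC(=O)CC(C)=O)C=O | intermediate
20 | 8-acetyl-C8=C9 spiro lactone, 1-OH and 5-CH2OBn cis to C20 | O[C@H]1CCC(C)(C)[C@@H](COCc3ccccc3)[C@@]12COC(=O)C(C(C)=O)=C2 | intermediate
21 | 1-O-acetyl derivative of 20 | CC(=O)O[C@H]1CCC(C)(C)[C@@H](COCc3ccccc3)[C@@]12COC(=O)C(C(C)=O)=C2 | intermediate
22 | 2-(trimethylsilyloxy)buta-1,3-diene | C=CC(=C)O[Si](C)(C)C | starting material
23 | cis-fused ring C adduct: 1-OAc, 8-acetyl, C12(OSiMe3)=C13, H9 cis to the acetyl group | CC(=O)O[C@H]1CCC(C)(C)[C@@H](COCc4ccccc4)[C@@]12COC(=O)[C@@]3(C(C)=O)CC=C(O[Si](C)(C)C)C[C@@H]23 | intermediate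
24 | bromomethyl ketone of 23 (C16 bromide) | CC(=O)O[C@H]1CCC(C)(C)[C@@H](COCc4ccccc4)[C@@]12COC(=O)[C@@]3(C(=O)CBr)CC=C(O[Si](C)(C)C)C[C@@H]23 | intermediate
25 | 1-acetoxy-6-benzyloxy-12,15-dioxo-17-nor-6,7-secokauran-7,20-olide | CC(=O)O[C@H]1CCC(C)(C)[C@@H](COCc4ccccc4)[C@@]12COC(=O)[C@@]13C[C@@H](C(=O)C[C@H]12)CC3=O | intermediate
26 | C12 tosylhydrazone of 25 | CC(=O)O[C@H]1CCC(C)(C)[C@@H](COCc4ccccc4)[C@@]12COC(=O)[C@@]13C[C@@H](C(=NNS(=O)(=O)c5ccc(C)cc5)C[C@H]12)CC3=O | intermediate
27 | 1-acetoxy-6-benzyloxy-15-oxo-17-nor-6,7-secokauran-7,20-olide | CC(=O)O[C@H]1CCC(C)(C)[C@@H](COCc4ccccc4)[C@@]12COC(=O)[C@@]13C[C@@H](CC[C@H]12)CC3=O | intermediate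
28 | 1-acetoxy-6-benzyloxy-15-oxo-6,7-secokaur-16-en-7,20-olide | CC(=O)O[C@H]1CCC(C)(C)[C@@H](COCc4ccccc4)[C@@]12COC(=O)[C@@]13C[C@@H](CC[C@H]12)C(=C)C3=O | intermediate
29 | (16R)-1-acetoxy-6-hydroxy-15-oxo-6,7-secokauran-7,20-olide | CC(=O)O[C@H]1CCC(C)(C)[C@@H](CO)[C@@]12COC(=O)[C@@]13C[C@@H](CC[C@H]12)[C@@H](C)C3=O | intermediate
30 | C6 aldehyde of 29 | CC(=O)O[C@H]1CCC(C)(C)[C@@H](C=O)[C@@]12COC(=O)[C@@]13C[C@@H](CC[C@H]12)[C@@H](C)C3=O | intermediate
31 | (1S,5R,8S,9S,10S,13R,16R)-1-acetoxy-15-oxo-6,7-secokauran-7,20-olid-6-oic acid | CC(=O)O[C@H]1CCC(C)(C)[C@@H](C(=O)O)[C@@]12COC(=O)[C@@]13C[C@@H](CC[C@H]12)[C@@H](C)C3=O | target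

**Step count and least certain steps**

Total step count: 18. Longest linear sequence: 17 (steps 1–3 and 5–18; step 4 is a one-step branch).

Step 7 (key step). Most likely to go wrong: migration of the less substituted ring carbon C2 in place of C5, or sluggish ionisation that lets bromide capture C10 or erodes the PMB ether; both chelated rotamers are accessible, so the choice between C2 and C5 rests on migratory aptitude alone. Fallback, from 13: silylation of the tertiary hydroxyl (Me3SiOTf, 2,6-lutidine) gives trimethylsilyl ether F1. TiCl4 in CH2Cl2 at −78 °C then triggers the rearrangement of the epoxy silyl ether, in which the push of the silyloxy group makes the shift concerted with C–O cleavage. Aqueous work-up returns to the route at 14.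

Step 14. Most likely to go wrong: loss of chemoselectivity in the bromination (attack at C13 of the silyl enol ether, or proton transfer between the enolate and the bromoketone leading to dibromination), because two enol derivatives are present. Fallback, from 23: Me3SiOTf/Et3N converts the acetyl group into its enol silane, giving bis(enol silane) F2. Oxidation with (NH4)2Ce(NO3)6 and NaHCO3 in MeCN at −20 °C should join C13 and C16 by the known oxidative coupling of silyl bis-enol ethers to 1,4-diketones, without any halogenation. It returns to the route at 25.

Step 13. Most likely to go wrong: slow cycloaddition at the neopentyl C9 with poor facial selectivity, or diversion into a hetero-Diels–Alder reaction through the acetyl oxygen. Fallback, from 21 and 22, stepwise and ionic: TiCl4-promoted Mukaiyama–Michael addition at −78 °C gives, after desilylating work-up, vinyl ketone F3. Cs2CO3 in MeCN closes ring C by intramolecular Michael addition of C8 to C14, giving ring C ketone F4. LiN(SiMe3)2 (2.2 equiv)/Me3SiCl at −78 °C should enolise the ring ketone kinetically toward the less hindered C13, and the acetyl group, to give F2. F2 is then coupled oxidatively as in the fallback of step 14 and returns to the route at 25.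

Step 15. Most likely to go wrong: hydrazone formation also at the C15 ketone, or incomplete reduction with alkene formation, because both carbonyls are ketones and differ only in hindrance. Fallback, from 25: ethane-1,2-dithiol and BF3·OEt2 at 0 °C should give the C12 dithiolane F5 selectively, since thioketalisation is very sensitive to the neopentyl environment of C15. Desulfurisation with Raney Ni in EtOH at rt returns to the route at 27.

Step 2. Most likely to go wrong: incomplete facial control or partial epimerisation during hydrazone cleavage, since a cross-conjugated azaenolate of an enone hydrazone is used and the product has an acidic α-centre next to a β-alkoxy group. Fallback, from 1: LiN(iPr)2/Me3SiCl gives the silyl dienol ether F6. Catalytic asymmetric hydroxymethylation with aqueous formaldehyde (Sc(OTf)3, chiral 2,2'-bipyridine diol ligand) gives (S)-5-(hydroxymethyl)-4,4-dimethylcyclopent-2-en-1-one F7. Acid-catalysed benzylation with benzyl 2,2,2-trichloroacetimidate (TfOH cat.) returns to the route at 6.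

Further compounds
F1 | step 7 | trimethylsilyl ether of 13 | C[Si](C)(C)O[C@]1(CCC(C)(C)[C@H]1COCc2ccccc2)[C@]3(CO3)COCc4ccc(OC)cc4
F2 | step 14 | bis(trimethylsilyl enol ether) of the ring C ketone and the C8 acetyl group | CC(=O)O[C@H]1CCC(C)(C)[C@@H](COCc4ccccc4)[C@@]12COC(=O)[C@@]3(C(=C)O[Si](C)(C)C)CC=C(O[Si](C)(C)C)C[C@@H]23
F3 | step 13 | open-chain Michael adduct (C9–CH2–CO–CH=CH2, C8 epimerisable) | CC(=O)O[C@H]1CCC(C)(C)[C@@H](COCc3ccccc3)[C@@]12COC(=O)C(C(C)=O)[C@H]2CC(=O)C=C
F4 | step 13 | ring C ketone (C12=O) with 8-acetyl group | CC(=O)O[C@H]1CCC(C)(C)[C@@H](COCc4ccccc4)[C@@]12COC(=O)[C@@]3(C(C)=O)CCC(=O)C[C@@H]23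
F5 | step 15 | C12 1,3-dithiolane of 25 | CC(=O)O[C@H]1CCC(C)(C)[C@@H](COCc4ccccc4)[C@@]12COC(=O)[C@@]13C[C@@H](C5(SCCS5)C[C@H]12)CC3=O
F6 | step 2 | 5,5-dimethyl-2-(trimethylsilyloxy)cyclopenta-1,3-diene | C[Si](C)(C)OC1=CC(C)(C)C=C1
F7 | step 2 | (S)-5-(hydroxymethyl)-4,4-dimethylcyclopent-2-en-1-one | O=C1C=CC(C)(C)[C@H]1CO
A1 | alternative 1 | cyclopropane-fused bicyclo[3.2.1]octanone | CC(=O)O[C@H]1CCC(C)(C)[C@@H](C(=O)OC(C)(C)C)[C@@]12COC(=O)[C@@]13C[C@H]4[C@@H](C[C@H]12)[C@H]4C3=O
A2 | alternative 2 | bicyclo[3.2.1]octane lactone with 16-methylene group | CC(C)(C)[Si](C)(C)O[C@H]1CCC(C)(C)[C@@H](COCc2ccccc2)[C@@]12COC(=O)[C@@]13C[C@@H](CC[C@H]12)C(=C)C3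
A3 | alternative 3 | bicyclo[3.2.1]oct-2-en-6-one with C16 methyl | CC(C)(C)[Si](C)(C)O[C@H]1CCC(C)(C)[C@@H](COCc2ccccc2)[C@]1(CO[Si](C)(C)C(C)(C)C)[C@@H]1C=C[C@@H]2C[C@@]1(COCc1ccc(OC)cc1)C(=O)[C@@H]2C
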